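## Structural features

The target is an achiral chain of five benzene rings (A to E) joined by four diaryl ether oxygens. It carries thirteen free phenolic OH groups and has no stereocentre, so no stereocentres stand next to each other. Ring A is a phloroglucinol whose C2 carries the ether oxygen to ring B. Ring B has C1–O–ring A, OH on C3 and C4, C5–O–ring C, and H on C2 and C6. Ring C is pentaoxygenated (C1–O–ring B, C2–O–ring D, OH on C3 to C5). Ring D is a 3,5-dihydroxyphenyl unit etherified at C1 (to ring C) and C4 (to ring E), and ring E is a 3,4,5-trihydroxyphenyl group.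

Three of the four ether oxygens (on ring A, on ring C C2 and on ring D C4) sit between two ortho oxygen substituents. Every ring is electron-rich, so none is activated for substitution by itself. The free polyphenol, with its pyrogallol, catechol and phloroglucinol units, is oxidised easily by air, above all in base. It must therefore be released last, from a robust per-O-methylated precursor, under acidic or neutral handling.

The real difficulty is the regiocontrolled formation of four aryl–oxygen bonds on rings without intrinsic activation, with thirteen oxygens placed correctly. The key step exploits the geometry of ring B: C4 is para to C1 and ortho to both C5 and C3. A formyl group on C4 activates C1 and C5 for displacement of fluoride by the ring A and ring C phenoxides, activates C3 for the last oxygen, and is finally converted into the C4 hydroxyl.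

## Logic of the disconnections

**17 ⇒ 16.** The twelve O–CH3 bonds are cut. Methyl ethers are the only protecting group that survives every basic and oxidative step and that comes ready-made in the commercial building blocks. The demand on the forward step is exhaustive ether cleavage by a boron trihalide without touching the diaryl ethers, under exclusion of air.

**16 ⇒ 14 (through 15).** The C4–OH bond of ring B is traced back to a C4–CHO bond by oxygen insertion. This reveals the carbonyl group that activates ring B for the earlier substitutions. The forward step needs aryl and not hydride migration. This is why a peracid is chosen over alkaline hydrogen peroxide: the latter is reliable only for ortho- or para-hydroxybenzaldehydes, and 14 has no free OH.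

**14 ⇒ 13.** The C3–OCH3 bond of ring B is cut to a C–F bond. This removes the last oxygen that the formyl group can deliver and leads back to a product of two substitutions on a trifluoroarene. The forward step needs displacement of fluoride by methoxide without exchange of the two aryloxy groups.

**13 ⇒ 9 + 10 + 11 (through 12).** The two aryl–oxygen bonds of ring B (C1–O to ring A and C5–O to ring C) are cut in one operation. The five-ring skeleton falls into a three-ring phenol, a one-ring phenol and a one-ring linchpin. The forward step needs the first phenoxide to attack the para fluorine only and the second to replace exactly one ortho fluorine.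

**9 ⇒ 7 (through 8).** The ring C phenol is traced back to an aldehyde by the same oxygen-insertion logic. The nucleophilic OH of 9 thereby becomes the group that activates the preceding ether formation. Aryl migration is favoured here by the ortho aryloxy and para methoxy groups.

**7 ⇒ 5 + 6.** The C2–O bond of ring C is cut on the ring C side. The crowded ring C carbon is thus the electrophile (a bromide ortho to the formyl group), and the nucleophile is a phenol with two free ortho positions. The forward step needs a copper-mediated substitution at a bromide flanked by CHO and OCH3.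

**5 ⇒ 3 (through 4).** The ring D phenol is again traced back to an aldehyde. The demand is aryl migration in a ring whose only para donor is the aryloxy group.

**3 ⇒ 1 + 2.** The C4–O bond of ring D is cut on the ring D side. The oxygen flanked by two methoxy groups is not asked to act as a hindered nucleophile. It is brought in by an unhindered, electron-rich phenol that attacks a bromide activated by the para formyl group. This leaves two catalogue compounds and shortens the way to 9 to four steps.

## Other disconnections considered

**Alternative 1:** The cut is the ring A bond between C2 (ether carbon) and the neighbouring C–OH carbon. It leads to the open-chain ester A2, methyl 6-[3-(benzyloxy)-4,5-dimethoxyphenoxy]-3,5-dioxohexanoate. In the forward key step the C6 carbanion of A2 would acylate itself on the ester carbonyl (Claisen cyclisation), and enolisation would give the 2-aryloxyphloroglucinol A1.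
- In favour: the ring A ether oxygen is installed as an ordinary alkyl aryl ether before ring A exists, so no di-ortho-substituted phenoxide has to react. Ring A also arrives with free OH groups.
- Against: C6 is the least acidic methylene of A2, so a polyanion is needed, and lactonisation to a 4-hydroxypyranone or aldol pathways can compete. A1 carries three free, nucleophilic phenols that would have to be masked again before the benzyl ether is removed and the ring C ether is made. Only one of the four ether bonds is solved.
- Comparison: on structure it addresses the A–B junction only, whereas the chosen plan forms both ring B ethers in one flask. On mechanism it is a carbanion acylation under strongly basic conditions, against two SNAr events under carbonate. On step economy it is longer, because A2 and the re-protection each cost several steps.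
- Equal or better: it is the better plan on two points. It has no ortho/para selectivity question, and three fewer methyl ethers must be cleaved at the end.

**Alternative 2:** The cut is the ring C bond between C1 and C2, the two ether-bearing carbons. It leads to the racemic cyclobutenone A4, 4-{(Z)-2-[2,3-dimethoxy-5-(2,4,6-trimethoxyphenoxy)phenoxy]ethenyl}-2,3,4-trimethoxycyclobut-2-en-1-one. On heating, A4 would open to a dienylketene, and 6π closure with tautomerisation would give the ring A–B–C phenol A3.
- In favour: the five oxygens of ring C are placed unambiguously by the connectivity of a squaric ester adduct. The conditions are neutral and thermal, and no copper coupling at the crowded ring C carbon is needed.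
- Against: A4 requires a (Z)-2-aryloxyvinyl metal reagent that carries the whole ring A–B unit, plus an O-methylation, and only the Z isomer can cyclise. The OH of A3 is flanked by OCH3 and an aryloxy group, so the last ether (to ring D) would have to be formed from a di-ortho-substituted phenol and an unactivated ring D–E electrophile. This is the least favourable bond formation of the whole problem. The ring A–B part must still be made first.
- Comparison: on structure it builds a ring, where the chosen plan builds only ether bonds from bought rings. On mechanism it is pericyclic against polar. On step economy it is clearly longer.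
- Equal or better: the regiochemistry of ring C oxygenation is superior to the chosen plan, which depends on the availability of 6 and on the copper step 3.

**Alternative 3:** The cut is two C–C bonds of ring B (C1–C2 and C5–C6). It leads to the racemic cyclobutenone A6 (3-ethoxy-4-methoxycyclobut-2-en-1-one) and the aryl ynol ether A7 (2-(ethynyloxy)-1,3,5-trimethoxybenzene). Forward, A6 would open to a vinylketene, add A7 by (2+2) cycloaddition, and give the phenol A5 after 4π opening and 6π closure (Danheiser benzannulation).
- In favour: the substitution pattern of ring B is fixed by how the two components join, not by competition among three fluorines. The OH of A5 sits exactly where the ring C ether must go and has only one ortho substituent.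
- Against: A7 must be made from the hindered, oxidisable phenol in two sensitive steps, and A6 is not a catalogue compound. A5 would then have to be joined to a ring C–D–E electrophile that is either unactivated or needs its own activating group.
- Comparison: on structure it constructs ring B de novo with the ring A ether in place, against use of a bought ring B. On mechanism it is a thermal pericyclic cascade against addition–elimination. On step economy it is longer, because both components and a ring C–D–E electrophile need separate syntheses.
- Equal or better: on regiochemical certainty at ring B it is better than the chosen plan. On the nucleophilicity of the phenol used for the B–C ether it is equal.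

Key step: step 5

Remark on the chemistry: 17 has no stereocentre and its diaryl ether axes are taken to rotate freely, so no stereochemical element has to be set. All ether-forming and deprotection steps are assumed to be run under argon because the phenols are oxidisable.

## Route

Step 1
Reactants: 1 4-bromo-3,5-dimethoxybenzaldehyde; 2 3,4,5-trimethoxyphenol
Product: 3 3,5-dimethoxy-4-(3,4,5-trimethoxyphenoxy)benzaldehyde (ring D–E aldehyde)
Conditions: CuI (10 mol %), picolinic acid (20 mol %), K3PO4 (2 equiv), DMSO, 90 °C, argon
Reagents that add atoms: none
Why: Ullmann-type C–O coupling in which the unhindered, electron-rich phenoxide of 2 displaces a bromide that the para formyl group activates, so that copper-assisted addition–elimination should overcome the two flanking methoxy groups; the aldehyde cannot enolise and should tolerate phosphate base.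

Step 2
Reactants: 3 3,5-dimethoxy-4-(3,4,5-trimethoxyphenoxy)benzaldehyde
Product: 5 3,5-dimethoxy-4-(3,4,5-trimethoxyphenoxy)phenol (ring D–E phenol), via the aryl formate 4 (not isolated)
Conditions: mCPBA (1.3 equiv), CH2Cl2, 0 °C to rt; aq. Na2S2O3/NaHCO3 wash; then K2CO3 (cat.), MeOH, rt
Reagents that add atoms: mCPBA, OOC(=O)c1cccc(Cl)c1
Why: Baeyer–Villiger (Dakin-type) oxidation: the peracid adds to the aldehyde and the aryl group, supported by the para aryloxy donor, should migrate to oxygen as it does in 3,4,5-trialkoxybenzaldehydes; the formate is then removed by base-catalysed methanolysis.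

Step 3
Reactants: 5 3,5-dimethoxy-4-(3,4,5-trimethoxyphenoxy)phenol; 6 2-bromo-3,4,5-trimethoxybenzaldehyde
Product: 7 2-[3,5-dimethoxy-4-(3,4,5-trimethoxyphenoxy)phenoxy]-3,4,5-trimethoxybenzaldehyde (ring C–D–E aldehyde)
Conditions: CuI (10 mol %), picolinic acid (20 mol %), K3PO4 (2 equiv), DMSO, 100 °C, argon
Reagents that add atoms: none
Why: Ullmann-type C–O coupling of a phenol with two free ortho positions with an ortho-bromobenzaldehyde, a substrate class in which the neighbouring carbonyl group assists the copper-mediated substitution; the crowded ring C carbon is thus the electrophile and not the nucleophile.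

Step 4
Reactants: 7 2-[3,5-dimethoxy-4-(3,4,5-trimethoxyphenoxy)phenoxy]-3,4,5-trimethoxybenzaldehyde
Product: 9 2-[3,5-dimethoxy-4-(3,4,5-trimethoxyphenoxy)phenoxy]-3,4,5-trimethoxyphenol (ring C–D–E phenol), via the aryl formate 8 (not isolated)
Conditions: mCPBA (1.3 equiv), CH2Cl2, 0 °C to rt; aq. Na2S2O3/NaHCO3 wash; then K2CO3 (cat.), MeOH, rt
Reagents that add atoms: mCPBA, OOC(=O)c1cccc(Cl)c1
Why: Baeyer–Villiger oxidation of a benzaldehyde with an ortho aryloxy and a para methoxy group, both of which strongly favour aryl migration; methanolysis of the formate should release the ring C phenol, whose OH has one free ortho position.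

Step 5
Reactants: 10 2,4,6-trifluorobenzaldehyde; 11 2,4,6-trimethoxyphenol; 9 2-[3,5-dimethoxy-4-(3,4,5-trimethoxyphenoxy)phenoxy]-3,4,5-trimethoxyphenol
Product: 13 2-{2-[3,5-dimethoxy-4-(3,4,5-trimethoxyphenoxy)phenoxy]-3,4,5-trimethoxyphenoxy}-6-fluoro-4-(2,4,6-trimethoxyphenoxy)benzaldehyde, via the 4-aryloxy-2,6-difluorobenzaldehyde 12 (not isolated)
Conditions: 11 (1.0 equiv), Cs2CO3 (1.2 equiv), DMF, 0 °C, then 10 (1.0 equiv), 0 °C to rt; then 9 (0.95 equiv), Cs2CO3 (1.5 equiv), 60 °C; argon
Reagents that add atoms: none
Why: Each substitution is an addition–elimination: the caesium phenoxide adds to a fluorine-bearing carbon, the charge of the Meisenheimer anion is taken up by the formyl group, and fluoride leaves. The closest known reaction types are the SNAr of ortho- and para-fluorobenzaldehydes with phenoxides and the stepwise substitution of polyfluoroarenes by two different nucleophiles. No ring is closed and no stereocentre is formed; the two new bonds are the C1–O and C5–O bonds of ring B. The first stage needs para selectivity, which should be secured by the more stable para-quinoid adduct, by a weakly coordinated phenoxide in DMF (no cation-directed ortho delivery), by the bulk of the 2,6-dimethoxyphenoxide next to the formyl-flanked ortho positions, and by the low temperature. In 12 the two remaining fluorines are equivalent, so the second stage has no site problem. Single substitution should follow from using 9 as the limiting reagent, from the crowding that the first ortho aryloxy group creates, and from the weaker acceptor strength of a formyl group conjugated to two aryloxy donors; this also explains why the second stage needs heating and the two events separate by temperature. Fluoride is displaced much faster than aryloxide, so exchange of the ring A ether is not expected at 60 °C. The hindered phenoxide of 11 is matched with the most reactive, least hindered site, and the valuable three-ring phenol 9 enters last.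

Step 6
Reactants: 13 2-{2-[3,5-dimethoxy-4-(3,4,5-trimethoxyphenoxy)phenoxy]-3,4,5-trimethoxyphenoxy}-6-fluoro-4-(2,4,6-trimethoxyphenoxy)benzaldehyde
Product: 14 2-{2-[3,5-dimethoxy-4-(3,4,5-trimethoxyphenoxy)phenoxy]-3,4,5-trimethoxyphenoxy}-6-methoxy-4-(2,4,6-trimethoxyphenoxy)benzaldehyde
Conditions: NaOMe (2 equiv), MeOH–THF, 60 °C
Reagents that add atoms: sodium methoxide, C[O-].[Na+]
Why: SNAr of the last fluorine, which is ortho to the formyl group, by methoxide; the two aryloxy groups are meta to the carbon attacked and do not sit on charge-bearing positions of the adduct, and fluoride is the far better leaving group, so ether exchange should stay negligible with a small excess of methoxide.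

Step 7
Reactants: 14 2-{2-[3,5-dimethoxy-4-(3,4,5-trimethoxyphenoxy)phenoxy]-3,4,5-trimethoxyphenoxy}-6-methoxy-4-(2,4,6-trimethoxyphenoxy)benzaldehyde
Product: 16 2-{2-[3,5-dimethoxy-4-(3,4,5-trimethoxyphenoxy)phenoxy]-3,4,5-trimethoxyphenoxy}-6-methoxy-4-(2,4,6-trimethoxyphenoxy)phenol, via the aryl formate 15 (not isolated)
Conditions: mCPBA (1.2 equiv), CH2Cl2, 0 °C; aq. Na2S2O3/NaHCO3 wash; then K2CO3 (cat.), MeOH, rt, argon
Reagents that add atoms: mCPBA, OOC(=O)c1cccc(Cl)c1
Why: Baeyer–Villiger oxidation of a 2,4,6-trioxygenated benzaldehyde, the most favourable case for aryl migration; the formate keeps the new electron-rich phenol masked while peracid is present, and it is unmasked only after the oxidant has been destroyed.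

Step 8
Reactants: 16 2-{2-[3,5-dimethoxy-4-(3,4,5-trimethoxyphenoxy)phenoxy]-3,4,5-trimethoxyphenoxy}-6-methoxy-4-(2,4,6-trimethoxyphenoxy)phenol
Product: 17 2-[3-{2-[3,5-dihydroxy-4-(3,4,5-trihydroxyphenoxy)phenoxy]-3,4,5-trihydroxyphenoxy}-4,5-dihydroxyphenoxy]benzene-1,3,5-triol (target)
Conditions: BBr3 (30 equiv), CH2Cl2, −78 °C to rt, argon; then ice–water; Sephadex LH-20 with degassed MeOH
Reagents that add atoms: none
Why: Lewis acid-mediated cleavage of all twelve aryl methyl ethers: boron coordinates each ether oxygen and bromide attacks the methyl carbon, while the diaryl ether bonds offer no carbon open to such attack; acidic, oxygen-free work-up protects the polyphenol.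

## Compound list

1 | 4-bromo-3,5-dimethoxybenzaldehyde | O=Cc1cc(OC)c(Br)c(OC)c1 | starting material
2 | 3,4,5-trimethoxyphenol | COc1cc(O)cc(OC)c1OC | starting material
3 | 3,5-dimethoxy-4-(3,4,5-trimethoxyphenoxy)benzaldehyde | O=Cc1cc(OC)c(Oc2cc(OC)c(OC)c(OC)c2)c(OC)c1 | intermediate
4 | 3,5-dimethoxy-4-(3,4,5-trimethoxyphenoxy)phenyl formate | O=COc1cc(OC)c(Oc2cc(OC)c(OC)c(OC)c2)c(OC)c1 | intermediate
5 | 3,5-dimethoxy-4-(3,4,5-trimethoxyphenoxy)phenol | Oc1cc(OC)c(Oc2cc(OC)c(OC)c(OC)c2)c(OC)c1 | intermediate
6 | 2-bromo-3,4,5-trimethoxybenzaldehyde | O=Cc1cc(OC)c(OC)c(OC)c1Br | starting material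
7 | 2-[3,5-dimethoxy-4-(3,4,5-trimethoxyphenoxy)phenoxy]-3,4,5-trimethoxybenzaldehyde | O=Cc1cc(OC)c(OC)c(OC)c1Oc1cc(OC)c(Oc2cc(OC)c(OC)c(OC)c2)c(OC)c1 | intermediate
8 | 2-[3,5-dimethoxy-4-(3,4,5-trimethoxyphenoxy)phenoxy]-3,4,5-trimethoxyphenyl formate | O=COc1cc(OC)c(OC)c(OC)c1Oc1cc(OC)c(Oc2cc(OC)c(OC)c(OC)c2)c(OC)c1 | intermediate
9 | 2-[3,5-dimethoxy-4-(3,4,5-trimethoxyphenoxy)phenoxy]-3,4,5-trimethoxyphenol | Oc1cc(OC)c(OC)c(OC)c1Oc1cc(OC)c(Oc2cc(OC)c(OC)c(OC)c2)c(OC)c1 | intermediate
10 | 2,4,6-trifluorobenzaldehyde | O=Cc1c(F)cc(F)cc1F | starting material
11 | 2,4,6-trimethoxyphenol | COc1cc(OC)c(O)c(OC)c1 | starting material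
12 | 2,6-difluoro-4-(2,4,6-trimethoxyphenoxy)benzaldehyde | O=Cc1c(F)cc(Oc2c(OC)cc(OC)cc2OC)cc1F | intermediate
13 | 2-{2-[3,5-dimethoxy-4-(3,4,5-trimethoxyphenoxy)phenoxy]-3,4,5-trimethoxyphenoxy}-6-fluoro-4-(2,4,6-trimethoxyphenoxy)benzaldehyde | O=Cc1c(F)cc(Oc2c(OC)cc(OC)cc2OC)cc1Oc1cc(OC)c(OC)c(OC)c1Oc1cc(OC)c(Oc2cc(OC)c(OC)c(OC)c2)c(OC)c1 | intermediate
14 | 2-{2-[3,5-dimethoxy-4-(3,4,5-trimethoxyphenoxy)phenoxy]-3,4,5-trimethoxyphenoxy}-6-methoxy-4-(2,4,6-trimethoxyphenoxy)benzaldehyde | O=Cc1c(OC)cc(Oc2c(OC)cc(OC)cc2OC)cc1Oc1cc(OC)c(OC)c(OC)c1Oc1cc(OC)c(Oc2cc(OC)c(OC)c(OC)c2)c(OC)c1 | intermediate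
15 | 2-{2-[3,5-dimethoxy-4-(3,4,5-trimethoxyphenoxy)phenoxy]-3,4,5-trimethoxyphenoxy}-6-methoxy-4-(2,4,6-trimethoxyphenoxy)phenyl formate | O=COc1c(OC)cc(Oc2c(OC)cc(OC)cc2OC)cc1Oc1cc(OC)c(OC)c(OC)c1Oc1cc(OC)c(Oc2cc(OC)c(OC)c(OC)c2)c(OC)c1 | intermediate
16 | 2-{2-[3,5-dimethoxy-4-(3,4,5-trimethoxyphenoxy)phenoxy]-3,4,5-trimethoxyphenoxy}-6-methoxy-4-(2,4,6-trimethoxyphenoxy)phenol | Oc1c(OC)cc(Oc2c(OC)cc(OC)cc2OC)cc1Oc1cc(OC)c(OC)c(OC)c1Oc1cc(OC)c(Oc2cc(OC)c(OC)c(OC)c2)c(OC)c1 | intermediate
17 | 2-[3-{2-[3,5-dihydroxy-4-(3,4,5-trihydroxyphenoxy)phenoxy]-3,4,5-trihydroxyphenoxy}-4,5-dihydroxyphenoxy]benzene-1,3,5-triol | Oc1cc(O)c(Oc2cc(O)c(O)c(Oc3cc(O)c(O)c(O)c3Oc3cc(O)c(Oc4cc(O)c(O)c(O)c4)c(O)c3)c2)c(O)c1 | target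

## Step count and least certain steps

Total step count: 8. Longest linear sequence: 8 steps (1 and 2 to 17); 6, 10 and 11 enter as bought compounds.

**Step 5 (key step).** The most likely failure is insufficient discrimination between the para and the two ortho fluorines in the first stage, which would give regioisomeric ethers that the second stage turns into isomers of 13. Over-substitution at the second ortho fluorine, or aryloxide exchange at the para position if the second stage is forced, is the second concern. The electronic preference for para attack is modest and the ortho positions are favoured statistically.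
Fallback: the first ether is made without any site competition. It sets out from 11. SNAr of 11 on excess 1,3,5-trifluorobenzene (Cs2CO3, DMSO, 130 °C, sealed vessel) should give 2-(3,5-difluorophenoxy)-1,3,5-trimethoxybenzene F1. Deprotonation of F1 at the carbon between the two fluorines (LDA, THF, −78 °C), which is the most acidic site, followed by DMF and aqueous HCl, should give 12 as an isolated, isomer-free compound. Treatment of 12 with 9 and Cs2CO3 in DMF at 60 °C then comes back to the route at 13.

**Step 1.** Slow copper-mediated substitution at a bromide flanked by two methoxy groups, with competing hydrodebromination and oxidative loss of the electron-rich phenoxide, is the main danger.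
Fallback: the roles of the two rings are exchanged. Step 1 is the first step, so the fallback cannot set out from an earlier intermediate. It replaces the starting pair 1 and 2 by commercial syringaldehyde and (3,4,5-trimethoxyphenyl)boronic acid, joined by Chan–Lam coupling (Cu(OAc)2 2 equiv, pyridine, 4 Å molecular sieves, CH2Cl2, air, rt). This oxidative coupling runs at room temperature and is known to accept di-ortho-substituted phenols. It comes back to the route at 3.

**Step 3.** Crowding at the ring C bromide (between CHO and OCH3) and the electron-rich ring may retard the coupling, so that reduction of the C–Br bond or base-induced reactions of the aldehyde take over.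
Fallback: the copper step is replaced by an uncatalysed addition–elimination, which is much less sensitive to crowding because the nucleophile approaches perpendicular to the ring. It sets out from 5, which is heated with the known 2-fluoro-3,4,5-trimethoxybenzaldehyde F2 and Cs2CO3 in DMSO at 120 °C, and it comes back to the route at 7.

**Step 7.** The peracid may attack the very electron-rich rings (hydroxylation and quinone formation) in competition with the carbonyl group, or hydride migration may divert material to the benzoic acid.
Fallback: the oxygen is introduced with nucleophilic, alkaline peroxide. It sets out from 13. The last fluorine is replaced by a hydroxide equivalent (2-(methylsulfonyl)ethanol, NaH, DMF, 0 °C to rt; substitution then β-elimination) to give the salicylaldehyde 2-{2-[3,5-dimethoxy-4-(3,4,5-trimethoxyphenoxy)phenoxy]-3,4,5-trimethoxyphenoxy}-6-hydroxy-4-(2,4,6-trimethoxyphenoxy)benzaldehyde F3. A classical Dakin oxidation (H2O2, aq. NaOH, argon, 0 °C, acidic work-up) should give the catechol 3-{2-[3,5-dimethoxy-4-(3,4,5-trimethoxyphenoxy)phenoxy]-3,4,5-trimethoxyphenoxy}-5-(2,4,6-trimethoxyphenoxy)benzene-1,2-diol F4. Cleavage of its eleven methyl ethers with BBr3 as in step 8 comes back to the route at 17. This detour also avoids the methoxide of step 6.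

**Step 8.** Incomplete cleavage of the twelve methyl ethers would leave partly methylated phenols that are hard to remove, and air oxidation of the free polyphenol may occur during work-up and chromatography.
Fallback: the product is purified as a stable derivative. It sets out from 16. After BBr3 treatment and aqueous quench, the crude phenol mixture is acetylated at once (Ac2O, pyridine, rt) to the tridecaacetate of 17 F5. F5 can be separated on silica from any acetate that still carries a methyl group. Acid-catalysed methanolysis (HCl in degassed MeOH, rt) with evaporation of the volatiles comes back to the route at 17.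

## Further compounds

F1 | step 5 | 2-(3,5-difluorophenoxy)-1,3,5-trimethoxybenzene | COc1cc(OC)c(Oc2cc(F)cc(F)c2)c(OC)c1
F0 | step 1 | none | none
F2 | step 3 | 2-fluoro-3,4,5-trimethoxybenzaldehyde | O=Cc1cc(OC)c(OC)c(OC)c1F
F3 | step 7 | 2-{2-[3,5-dimethoxy-4-(3,4,5-trimethoxyphenoxy)phenoxy]-3,4,5-trimethoxyphenoxy}-6-hydroxy-4-(2,4,6-trimethoxyphenoxy)benzaldehyde | O=Cc1c(O)cc(Oc2c(OC)cc(OC)cc2OC)cc1Oc1cc(OC)c(OC)c(OC)c1Oc1cc(OC)c(Oc2cc(OC)c(OC)c(OC)c2)c(OC)c1
F4 | step 7 | 3-{2-[3,5-dimethoxy-4-(3,4,5-trimethoxyphenoxy)phenoxy]-3,4,5-trimethoxyphenoxy}-5-(2,4,6-trimethoxyphenoxy)benzene-1,2-diol | Oc1c(O)cc(Oc2c(OC)cc(OC)cc2OC)cc1Oc1cc(OC)c(OC)c(OC)c1Oc1cc(OC)c(Oc2cc(OC)c(OC)c(OC)c2)c(OC)c1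
F5 | step 8 | tridecaacetate of 17 (all thirteen OH groups as acetates) | CC(=O)Oc1cc(OC(C)=O)c(Oc2cc(OC(C)=O)c(OC(C)=O)c(Oc3cc(OC(C)=O)c(OC(C)=O)c(OC(C)=O)c3Oc3cc(OC(C)=O)c(Oc4cc(OC(C)=O)c(OC(C)=O)c(OC(C)=O)c4)c(OC(C)=O)c3)c2)c(OC(C)=O)c1
A1 | alternative 1 | 2-[3-(benzyloxy)-4,5-dimethoxyphenoxy]benzene-1,3,5-triol | Oc1cc(O)c(Oc2cc(OC)c(OC)c(OCc3ccccc3)c2)c(O)c1
A2 | alternative 1 | methyl 6-[3-(benzyloxy)-4,5-dimethoxyphenoxy]-3,5-dioxohexanoate | COC(=O)CC(=O)CC(=O)COc1cc(OC)c(OC)c(OCc2ccccc2)c1
A3 | alternative 2 | 6-[2,3-dimethoxy-5-(2,4,6-trimethoxyphenoxy)phenoxy]-2,3,4-trimethoxyphenol | Oc1c(OC)c(OC)c(OC)cc1Oc1cc(Oc2c(OC)cc(OC)cc2OC)cc(OC)c1OC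
A4 | alternative 2 | 4-{(Z)-2-[2,3-dimethoxy-5-(2,4,6-trimethoxyphenoxy)phenoxy]ethenyl}-2,3,4-trimethoxycyclobut-2-en-1-one (racemic) | COC1=C(OC)C(OC)(/C=C\Oc2cc(Oc3c(OC)cc(OC)cc3OC)cc(OC)c2OC)C1=O
A5 | alternative 3 | 3-ethoxy-2-methoxy-5-(2,4,6-trimethoxyphenoxy)phenol | CCOc1cc(Oc2c(OC)cc(OC)cc2OC)cc(O)c1OC
A6 | alternative 3 | 3-ethoxy-4-methoxycyclobut-2-en-1-one (racemic) | CCOC1=CC(=O)C1OC
A7 | alternative 3 | 2-(ethynyloxy)-1,3,5-trimethoxybenzene | C#COc1c(OC)cc(OC)cc1OC
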